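The meeting was called on one question: how much D stands at the end of each of the three new flasks, with the south and south-west runs as evidence.

| setting | south | south-west | blue | ochre | grey |
|---|---|---|---|---|---|
| Z | 0.0050 M | 0.0050 M | 0.0050 M | 0.0050 M | 0.0050 M |
| L | 1.1 equiv | 2.2 equiv | 0.800 equiv | 1.20 equiv | 1.50 equiv |
| remark | run made earlier | run made earlier |  |  |  |
| time |  |  | 4.0 min | 4.0 min | 4.0 min |

| run | time / min | D / % | G / % | Z / % |
|---|---|---|---|---|
| south | 0.333 | 12 | 32 | 34 |
| south | 0.500 | 10 | 34 | 29 |
| south | 0.667 | 10 | 35 | 20 |
| south | 1.00 | 13 | 37 | 18 |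
| south | 1.50 | 8 | 43 | 16 |
| south | 2.50 | 7 | 40 | 14 |
| south | 4.00 | 9 | 40 | 14 |
| south-west | 0.200 | 12 | 39 | 18 |
| south-west | 0.667 | 1 | 43 | 3 |
| south-west | 1.00 | 0 | 44 | 0 |
| south-west | 1.50 | 2 | 40 | 1 |
| south-west | 2.50 | 2 | 36 | 0 |
| south-west | 3.00 | 0 | 36 | 0 |
| south-west | 4.00 | 0 | 32 | 0 |

(scatter of a reading: 1.5 percentage points)

- how much D is there at the end, in percent of the Z charged: for each flask in turn (blue, ochre, grey)



The analyst reported that Z in the south run stopped falling, reading 14% at 2.50 min and 14% at 4.00 min; she took this as the mark of L as limiting reagent there, so that the south run had spent 1.28 equivalents of L per equivalent of Z lost.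

The kineticist proposed dropping time altogether, arguing that if L uses D as fast as it uses Z, each in proportion to itself, and a fixed share of the lost Z becomes D, then the ratio of D to Z gains the same step for each power of ten by which Z falls. From the first and last south readings he read 0.753 as the climb, the gain in the ratio of D to Z per power of ten of fall in Z. The analyst objected that the south-west reading at 0.200 min gives 0.895, but she let the climb stand as a reading, given a scatter of 1.5 percentage points on a D of 12%.

The chair then had the two combined, as his own reckoning. Counted at that spending, Z comes to 37.5% in blue, so his estimate of D there is the climb times that Z times its powers of ten of fall, 12.0%; in ochre the count puts Z at 6.18%, which gives 5.63%. For grey the charge of 1.50 equiv is more than the spending of 1.28, so the count gives a negative Z, −17.2%, and the chair entered no number.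

The forecast, on the ground that “Each run stops when L runs out”, gave 15%, 7.5% and 1% for blue, ochre and grey, higher than the chair's figures for blue and ochre.

The flasks give 13.0%, 7.39% and 1.01% of D in blue, ochre and grey, under this scheme:

    Z + L → G + J (k = 12.0 /M/s)
    Z + L → D + J (k = 6.50 /M/s)
    L + G → Q + J (k = 0.640 /M/s)
    L + D → Q + J (k = 18.0 /M/s)
    G ⇌ E (K = 0.340, k = 0.190 /s)

Blue holds D at 13.0% with L at 0.286% of its own charge at 2.00 min, and D is still 13.0% at 40.0 min. Laid on the 32% of Z that blue keeps, the climb gives 11.9% of D against the 13.0% found; laid on the 0.51% of Z left in grey at 4.00 min, it gives 0.874%, where grey holds 1.01%.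

(All runs were generated by integration from invented constants; scatter was added.)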